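**Plan**

- Retrosynthesis: the two MOM acetals come off last. The C3–C4 bond of pyrone ring B (O1, C2 lactone carbonyl, C3 with the bridge CH2, C4–OH, C5–Me, C6–Et) is then cut, then the enol-ester C–O bond at O1–C2, then the side chain and the three ring–carbon bonds of ring A.
- Enabling feature: C4, C5, C6 and O1 of ring B are the enol of methyl 2-methyl-3-oxopentanoate; C2, C3 and the bridge CH2 are a 3-arylpropanoyl group on that enol oxygen. The bridge carbon is therefore never made by joining two finished rings.
- Forward: ring A (in order around the ring: bridge carbon, OH, prenyl, OH, isobutyryl, OMe) is filled by three directed metalations of bis-MOM 5-methoxyresorcinol. The aldehyde at the bridge position is extended with Meldrum's acid to the propanoic acid, which is hung on the keto-ester enol oxygen. Ring B, the only ring made, closes last.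
- Stereochemistry: the target has no stereocentre. Only the Z geometry of the C5=C6 enol-ester alkene matters; it is set in step 8 by a sodium chelate.

Key step: step 9

Remark on the chemistry: compounds 8, 9, 10 and 16 are racemates; their stereocentres are erased in steps 5 and 8, so this has no consequence.

**Route**

Step 1
Reactants: 1 5-methoxyresorcinol
Product: 2 1-methoxy-3,5-bis(methoxymethoxy)benzene
Conditions: MOMCl, iPr2NEt, CH2Cl2, 0 °C to rt
Reagents that add atoms: chloromethyl methyl ether (MOMCl), COCCl
Why: Williamson-type O-alkylation of both phenols gives the MOM acetals, which later serve as directing groups for ortho-lithiation.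

Step 2
Reactants: 2 1-methoxy-3,5-bis(methoxymethoxy)benzene; 3 prenyl bromide
Product: 5 5-methoxy-1,3-bis(methoxymethoxy)-2-(3-methylbut-2-en-1-yl)benzene, via aryllithium 4 (not isolated)
Conditions: n-BuLi, THF, 0 °C; CuBr·SMe2 (10 mol%), then 3, −78 °C to rt
Reagents that add atoms: none
Why: Directed ortho-metalation should occur at the carbon flanked by the two MOM ethers (the strongest cooperative pair), and the copper-assisted allylation of the aryllithium by prenyl bromide is expected at the primary carbon (SN2).

Step 3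
Reactants: 5 5-methoxy-1,3-bis(methoxymethoxy)-2-(3-methylbut-2-en-1-yl)benzene; 6 isobutyraldehyde
Product: 8 1-[6-methoxy-2,4-bis(methoxymethoxy)-3-(3-methylbut-2-en-1-yl)phenyl]-2-methylpropan-1-ol (racemic), via aryllithium 7 (not isolated)
Conditions: n-BuLi, TMEDA, THF, 0 °C; 6, −78 °C to rt; H2O
Reagents that add atoms: none
Why: A second directed ortho-metalation at either of the two equivalent CH positions (each between OMOM and OMe) and 1,2-addition to the aldehyde install the isobutyryl carbons as a carbinol that tolerates the next organolithium step.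

Step 4
Reactants: 8 1-[6-methoxy-2,4-bis(methoxymethoxy)-3-(3-methylbut-2-en-1-yl)phenyl]-2-methylpropan-1-ol
Product: 10 3-(1-hydroxy-2-methylpropyl)-2-methoxy-4,6-bis(methoxymethoxy)-5-(3-methylbut-2-en-1-yl)benzaldehyde (racemic), via dilithio alkoxide 9 (not isolated)
Conditions: n-BuLi (2.3 equiv), TMEDA, THF, −20 to 0 °C; DMF, −78 °C to rt; H2O
Reagents that add atoms: N,N-dimethylformamide (DMF), CN(C)C=O
Why: The first equivalent of base forms the inert lithium alkoxide, the second metalates the last ring CH (between OMOM and OMe, directed ortho-metalation), and DMF formylates the aryllithium (Bouveault-type formylation).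

Step 5
Reactants: 10 3-(1-hydroxy-2-methylpropyl)-2-methoxy-4,6-bis(methoxymethoxy)-5-(3-methylbut-2-en-1-yl)benzaldehyde
Product: 11 2-methoxy-4,6-bis(methoxymethoxy)-5-(3-methylbut-2-en-1-yl)-3-(2-methylpropanoyl)benzaldehyde
Conditions: Dess–Martin periodinane, CH2Cl2, rt
Reagents that add atoms: none
Why: Dess–Martin oxidation should convert the secondary benzylic alcohol into the ketone without touching the aldehyde, the prenyl alkene or the MOM acetals, and it removes the racemic carbinol centre.

Step 6
Reactants: 11 2-methoxy-4,6-bis(methoxymethoxy)-5-(3-methylbut-2-en-1-yl)-3-(2-methylpropanoyl)benzaldehyde; 12 Meldrum's acid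
Product: 14 5-{[2-methoxy-4,6-bis(methoxymethoxy)-5-(3-methylbut-2-en-1-yl)-3-(2-methylpropanoyl)phenyl]methyl}-2,2-dimethyl-1,3-dioxane-4,6-dione, via alkylidene Meldrum's acid 13 (not isolated)
Conditions: Hantzsch ester, L-proline (20 mol%), EtOH, rt
Reagents that add atoms: none
Why: Knoevenagel condensation followed in the same flask by conjugate hydride transfer from the Hantzsch ester (organocatalytic reductive alkylation) is expected to reduce only the doubly activated alkylidene, leaving the hindered aryl ketone and the prenyl alkene.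

Step 7
Reactants: 14 5-{[2-methoxy-4,6-bis(methoxymethoxy)-5-(3-methylbut-2-en-1-yl)-3-(2-methylpropanoyl)phenyl]methyl}-2,2-dimethyl-1,3-dioxane-4,6-dione
Product: 15 3-[2-methoxy-4,6-bis(methoxymethoxy)-5-(3-methylbut-2-en-1-yl)-3-(2-methylpropanoyl)phenyl]propanoic acid
Conditions: pyridine/H2O (10:1), 100 °C
Reagents that add atoms: water, O
Why: Hydrolytic opening of the Meldrum's acid ring and decarboxylation of the resulting malonic acid in hot wet pyridine should give the propanoic acid under non-acidic conditions that spare the MOM ethers.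

Step 8
Reactants: 15 3-[2-methoxy-4,6-bis(methoxymethoxy)-5-(3-methylbut-2-en-1-yl)-3-(2-methylpropanoyl)phenyl]propanoic acid; 16 methyl 2-methyl-3-oxopentanoate
Product: 19 methyl (2Z)-3-({3-[2-methoxy-4,6-bis(methoxymethoxy)-5-(3-methylbut-2-en-1-yl)-3-(2-methylpropanoyl)phenyl]propanoyl}oxy)-2-methylpent-2-enoate, via acid chloride 17 (not isolated), via sodium enolate 18 (not isolated)
Conditions: 15, 1-chloro-N,N,2-trimethylprop-1-en-1-amine, CH2Cl2, 0 °C to rt; separately 16, NaH, Et2O, 0 °C; then slow addition of 17, −20 °C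
Reagents that add atoms: none
Why: O-acylation of a chelated enolate: the acid chloride is made under neutral conditions, sodium bridges the two oxygens of the keto-ester enolate so the ester and the enolate oxygen are cis when the acyl group is captured (the control known for Z-enol phosphates and Z-enol triflates), and attack at carbon is disfavoured because it would build a quaternary centre.

Step 9
Reactants: 19 methyl (2Z)-3-({3-[2-methoxy-4,6-bis(methoxymethoxy)-5-(3-methylbut-2-en-1-yl)-3-(2-methylpropanoyl)phenyl]propanoyl}oxy)-2-methylpent-2-enoate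
Product: 22 6-ethyl-4-hydroxy-3-{[2-methoxy-4,6-bis(methoxymethoxy)-5-(3-methylbut-2-en-1-yl)-3-(2-methylpropanoyl)phenyl]methyl}-5-methyl-2H-pyran-2-one, via lithium ester enolate 20 (not isolated), via lithium pyronate 21 (not isolated)
Conditions: LiN(SiMe3)2 (3 equiv), THF, −78 to 0 °C; then 1 M HCl to pH 3, 0 °C
Reagents that add atoms: none
Why: Proposed new method: LiN(SiMe3)2 removes a proton from the CH2 next to the enol-ester carbonyl (the future C3), the lithium ester enolate adds to the methyl ester carbonyl held cis on the C5=C6 alkene to form C3–C4, methoxide leaves, and a second equivalent of base turns the 2,4-dioxo lactone into the lithium 4-pyronate, which makes the sequence irreversible. The closest known reaction type is the Dieckmann (intramolecular Claisen) closure of methyl O-acylsalicylates to 4-hydroxycoumarins and of beta-acyloxy esters to 5,6-dihydro-4-hydroxy-2-pyranones; here the benzene ring of the salicylate is replaced by an open-chain tetrasubstituted alkene. Ring B closes in a 6-(enolendo)-exo-trig mode, which is allowed for enolates. No stereocentre is formed. The step needs the enolate to cyclise faster than it ejects the keto-ester enolate as a ketene pair, which the low temperature and the six-membered transition state offered by the Z geometry from step 8 should secure; deprotonation of the hindered isobutyryl group is reversible and unproductive because that enolate has no ring of reasonable size to close.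

Step 10
Reactants: 22 6-ethyl-4-hydroxy-3-{[2-methoxy-4,6-bis(methoxymethoxy)-5-(3-methylbut-2-en-1-yl)-3-(2-methylpropanoyl)phenyl]methyl}-5-methyl-2H-pyran-2-one
Product: 23 3-{[2,4-dihydroxy-6-methoxy-3-(3-methylbut-2-en-1-yl)-5-(2-methylpropanoyl)phenyl]methyl}-6-ethyl-4-hydroxy-5-methyl-2H-pyran-2-one (CNP0149198.0)
Conditions: 3 M HCl, MeOH, rt
Reagents that add atoms: none
Why: Acid-catalysed acetal exchange with methanol removes both MOM ethers; conditions this mild are the usual way to unmask prenylated acylphloroglucinols and should not cyclise the prenyl group onto the flanking phenols.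

**Compound list**

1 | 5-methoxyresorcinol (5-methoxybenzene-1,3-diol) | COc1cc(O)cc(O)c1 | starting material
2 | 1-methoxy-3,5-bis(methoxymethoxy)benzene | COCOc1cc(OC)cc(OCOC)c1 | intermediate
3 | prenyl bromide (1-bromo-3-methylbut-2-ene) | CC(C)=CCBr | starting material
4 | [4-methoxy-2,6-bis(methoxymethoxy)phenyl]lithium | [Li]c1c(OCOC)cc(OC)cc1OCOC | intermediate
5 | 5-methoxy-1,3-bis(methoxymethoxy)-2-(3-methylbut-2-en-1-yl)benzene | COCOc1cc(OC)cc(OCOC)c1CC=C(C)C | intermediate
6 | isobutyraldehyde (2-methylpropanal) | CC(C)C=O | starting material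
7 | [6-methoxy-2,4-bis(methoxymethoxy)-3-(3-methylbut-2-en-1-yl)phenyl]lithium | [Li]c1c(OC)cc(OCOC)c(CC=C(C)C)c1OCOC | intermediate
8 | 1-[6-methoxy-2,4-bis(methoxymethoxy)-3-(3-methylbut-2-en-1-yl)phenyl]-2-methylpropan-1-ol (racemic) | CC(C)C(O)c1c(OC)cc(OCOC)c(CC=C(C)C)c1OCOC | intermediate
9 | lithium alkoxide of 8 lithiated at the remaining ring carbon (racemic) | CC(C)C(O[Li])c1c(OC)c([Li])c(OCOC)c(CC=C(C)C)c1OCOC | intermediate
10 | 3-(1-hydroxy-2-methylpropyl)-2-methoxy-4,6-bis(methoxymethoxy)-5-(3-methylbut-2-en-1-yl)benzaldehyde (racemic) | CC(C)C(O)c1c(OC)c(C=O)c(OCOC)c(CC=C(C)C)c1OCOC | intermediate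
11 | 2-methoxy-4,6-bis(methoxymethoxy)-5-(3-methylbut-2-en-1-yl)-3-(2-methylpropanoyl)benzaldehyde | CC(C)C(=O)c1c(OC)c(C=O)c(OCOC)c(CC=C(C)C)c1OCOC | intermediate
12 | Meldrum's acid (2,2-dimethyl-1,3-dioxane-4,6-dione) | CC1(C)OC(=O)CC(=O)O1 | starting material
13 | 5-{[2-methoxy-4,6-bis(methoxymethoxy)-5-(3-methylbut-2-en-1-yl)-3-(2-methylpropanoyl)phenyl]methylidene}-2,2-dimethyl-1,3-dioxane-4,6-dione | CC1(C)OC(=O)C(=Cc2c(OC)c(C(=O)C(C)C)c(OCOC)c(CC=C(C)C)c2OCOC)C(=O)O1 | intermediate
14 | 5-{[2-methoxy-4,6-bis(methoxymethoxy)-5-(3-methylbut-2-en-1-yl)-3-(2-methylpropanoyl)phenyl]methyl}-2,2-dimethyl-1,3-dioxane-4,6-dione | CC1(C)OC(=O)C(Cc2c(OC)c(C(=O)C(C)C)c(OCOC)c(CC=C(C)C)c2OCOC)C(=O)O1 | intermediate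
15 | 3-[2-methoxy-4,6-bis(methoxymethoxy)-5-(3-methylbut-2-en-1-yl)-3-(2-methylpropanoyl)phenyl]propanoic acid | OC(=O)CCc1c(OC)c(C(=O)C(C)C)c(OCOC)c(CC=C(C)C)c1OCOC | intermediate
16 | methyl 2-methyl-3-oxopentanoate (racemic) | CCC(=O)C(C)C(=O)OC | starting material
17 | 3-[2-methoxy-4,6-bis(methoxymethoxy)-5-(3-methylbut-2-en-1-yl)-3-(2-methylpropanoyl)phenyl]propanoyl chloride | ClC(=O)CCc1c(OC)c(C(=O)C(C)C)c(OCOC)c(CC=C(C)C)c1OCOC | intermediate
18 | sodium (Z)-enolate of methyl 2-methyl-3-oxopentanoate (chelated) | CC/C(O[Na])=C(\C)C(=O)OC | intermediate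
19 | methyl (2Z)-3-({3-[2-methoxy-4,6-bis(methoxymethoxy)-5-(3-methylbut-2-en-1-yl)-3-(2-methylpropanoyl)phenyl]propanoyl}oxy)-2-methylpent-2-enoate | CC/C(OC(=O)CCc1c(OC)c(C(=O)C(C)C)c(OCOC)c(CC=C(C)C)c1OCOC)=C(\C)C(=O)OC | intermediate
20 | lithium enolate of 19 at the acyloxy carbonyl (enolate geometry not fixed) | [Li]OC(=CCc1c(OC)c(C(=O)C(C)C)c(OCOC)c(CC=C(C)C)c1OCOC)O/C(CC)=C(/C)C(=O)OC | intermediate
21 | lithium 4-pyronate of 22 | CCc1oc(=O)c(Cc2c(OC)c(C(=O)C(C)C)c(OCOC)c(CC=C(C)C)c2OCOC)c(O[Li])c1C | intermediate
22 | 6-ethyl-4-hydroxy-3-{[2-methoxy-4,6-bis(methoxymethoxy)-5-(3-methylbut-2-en-1-yl)-3-(2-methylpropanoyl)phenyl]methyl}-5-methyl-2H-pyran-2-one | CCc1oc(=O)c(Cc2c(OC)c(C(=O)C(C)C)c(OCOC)c(CC=C(C)C)c2OCOC)c(O)c1C | intermediate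
23 | 3-{[2,4-dihydroxy-6-methoxy-3-(3-methylbut-2-en-1-yl)-5-(2-methylpropanoyl)phenyl]methyl}-6-ethyl-4-hydroxy-5-methyl-2H-pyran-2-one | CCc1oc(=O)c(Cc2c(O)c(CC=C(C)C)c(O)c(C(=O)C(C)C)c2OC)c(O)c1C | target

**Step count**

Total: 10 steps. Longest linear sequence: 10 steps (1 to 23); all other inputs are commercial.

**Steps most likely to fail**

Step 9 (bears the label). The ester enolate may fragment into a ketene and the keto-ester enolate before it cyclises, or the methoxide released may cleave unreacted enol ester. The fallback uses known chemistry, sets out from aldehyde 11 and comes back at 22; ring B is made separately and joined through the bridge carbon. Methyl 3-oxopentanoate is deprotonated twice (NaH, then n-BuLi, THF, 0 °C) to the dianion of methyl 3-oxopentanoate F1, which is acylated at its terminal carbanion with methyl propanoate to give methyl 4-methyl-3,5-dioxoheptanoate F2. DBU in refluxing toluene closes this to 6-ethyl-4-hydroxy-5-methyl-2H-pyran-2-one F3. The pyrone, aldehyde 11 and Hantzsch ester with catalytic L-proline (CH2Cl2, rt) then undergo three-component reductive alkylation. The Knoevenagel adduct, 3-arylidene-6-ethyl-5-methylpyran-2,4-dione F4, should be reduced in the flask before a second pyrone can add, giving 22.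

Step 8. Acylation may go to carbon, or the chelate may be lost so that the E isomer forms; the enolate may also convert the acid chloride into a ketene. The fallback separates geometry control from acyl transfer, sets out from 15 and 16 and comes back at 19. Sodium enolate 18 is silylated (Me3SiCl, Et2O, 0 °C) to methyl (Z)-2-methyl-3-(trimethylsilyloxy)pent-2-enoate F5; silicon can only go to oxygen, and the geometry can be checked and enriched by distillation on this small fragment. Acid 15 is converted with cyanuric fluoride and pyridine (CH2Cl2, 0 °C) into 3-[2-methoxy-4,6-bis(methoxymethoxy)-5-(3-methylbut-2-en-1-yl)-3-(2-methylpropanoyl)phenyl]propanoyl fluoride F6. Catalytic Bu4N[Ph3SiF2] in THF at −78 °C should then transfer the acyl group from the acyl fluoride to the oxygen of the silyl enol ether with retention of alkene geometry, giving 19.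

Step 4. The base may metalate the benzylic–allylic CH2 of the prenyl group instead of the ring, or ring metalation of the lithium alkoxide may stay incomplete. The fallback replaces deprotonation by halogen–metal exchange, sets out from 8 and comes back at 10. NBS (MeCN, −20 °C) should brominate the single free, strongly activated ring position to give 1-[3-bromo-2-methoxy-4,6-bis(methoxymethoxy)-5-(3-methylbut-2-en-1-yl)phenyl]-2-methylpropan-1-ol F7. t-BuLi (3.2 equiv, THF, −78 °C) deprotonates the hydroxyl and exchanges bromine faster than any C–H is removed, giving the same dilithio alkoxide 9, which DMF converts into 10 as in step 4.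

**Further compounds**

F1 | step 9 | dianion of methyl 3-oxopentanoate (sodium lithium salt) | C[CH-]C(=O)[CH-]C(=O)OC.[Na+].[Li+]
F2 | step 9 | methyl 4-methyl-3,5-dioxoheptanoate | CCC(=O)C(C)C(=O)CC(=O)OC
F3 | step 9 | 6-ethyl-4-hydroxy-5-methyl-2H-pyran-2-one | CCc1oc(=O)cc(O)c1C
F4 | step 9 | 6-ethyl-3-{[2-methoxy-4,6-bis(methoxymethoxy)-5-(3-methylbut-2-en-1-yl)-3-(2-methylpropanoyl)phenyl]methylidene}-5-methyl-2H-pyran-2,4(3H)-dione (alkene geometry not fixed) | CCC1=C(C)C(=O)C(=Cc2c(OC)c(C(=O)C(C)C)c(OCOC)c(CC=C(C)C)c2OCOC)C(=O)O1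
F5 | step 8 | methyl (Z)-2-methyl-3-(trimethylsilyloxy)pent-2-enoate | CC/C(O[Si](C)(C)C)=C(\C)C(=O)OC
F6 | step 8 | 3-[2-methoxy-4,6-bis(methoxymethoxy)-5-(3-methylbut-2-en-1-yl)-3-(2-methylpropanoyl)phenyl]propanoyl fluoride | O=C(F)CCc1c(OC)c(C(=O)C(C)C)c(OCOC)c(CC=C(C)C)c1OCOC
F7 | step 4 | 1-[3-bromo-2-methoxy-4,6-bis(methoxymethoxy)-5-(3-methylbut-2-en-1-yl)phenyl]-2-methylpropan-1-ol (racemic) | CC(C)C(O)c1c(OC)c(Br)c(OCOC)c(CC=C(C)C)c1OCOC
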